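The runs were computed for substances that don't exist; the scatter is artificial.

24.9% of target at the end of the blue run, with partner in large excess: that reading needs explaining.

| flask | starting material | coupling partner | protic impurity | remark | time |
|---|---|---|---|---|---|
| teal | 0.050 M | 0.016 M | 0.025 M | run made earlier |  |
| blue | 0.050 M | 0.30 M | 0.025 M | run made earlier |  |
| Sunday's | 0.050 M | 0.0300 M | 0.0250 M |  | 3.0 h |
| Friday's | 0.050 M | 0.0600 M | 0.0250 M |  | 3.0 h |
| Wednesday's | 0.050 M | 0.120 M | 0.0250 M |  | 3.0 h |
| Monday's | 0.050 M | 0.250 M | 0.0250 M |  | 3.0 h |
| Thursday's | 0.050 M | 0.500 M | 0.0250 M |  | 3.0 h |

| run | time / min | target / % |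
|---|---|---|
| teal | 8.00 | 5.0 |
| teal | 15.0 | 7.0 |
| teal | 25.0 | 9.8 |
| teal | 50.0 | 14.8 |
| teal | 90.0 | 18.6 |
| blue | 8.00 | 20.6 |
| blue | 25.0 | 23.2 |
| blue | 40.0 | 22.7 |
| blue | 60.0 | 24.8 |
| blue | 90.0 | 24.9 |

(scatter of a reading: 1 percentage point)

- the numbers in the tables scatter by 1 percentage point (one standard deviation)
- "hardly changes" means that all values lie within two and a half points (for a concentration: within two and a half percent of the largest)

* amount of target at the end, in percent of the starting material charged for Sunday's, Friday's, Wednesday's, Monday's, Thursday's, in this order
* how that number moves from the first to the last of them (falls, then rises / rises all the way / hardly changes / falls all the way / rises, then falls)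

*Where did the rest of the starting material in the blue run go?* Not to the protic impurity by itself, if one impurity takes one starting material. Its charge covers 50.0% of the starting material, while 75.1% did not become target. So the readings ask for a further loss.

*What is there to cause it?* Coupling partner stands at 6.00 times the starting material in the blue run. My wager is a loss route that goes with the square of the partner, while target goes with its first power.

*Write that down.* Let A be starting material, B partner, P target and L the loss. Target forms in proportion to A times B, and the loss in proportion to A times B squared. A cancels in the ratio, so dL/dP = ρB. Holding B at its charge and integrating gives L/P = ρB, so once the starting material has gone to P and L, the target's share of it is one over one plus ρB.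

*And ρ?* The blue run gives ρ = 10.1 M⁻¹, the starting material lost per target formed, per molar of charged partner. It is a selectivity factor scaled by the partner.

*Do the runs prove that order?* No. The teal run, still climbing at 18.6% after 90.0 min, does not separate it from a fixed ceiling. ρ also absorbs whatever the impurity took in the blue run and the partner's fall.

*What do you commit to?* Monday's at 28.5% and Thursday's at 16.6%, so the row ends falling. I leave the low end open, since Sunday's partner covers 60.0% of the starting material and the impurity's part there is unread.

The forecast differs: 24.8%, 25%, 25%, 25%, 25%, so hardly changes, on the ground that "all should reach the ceiling, about 25%".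

The flask gives 33.7%, 43.7%, 40.9%, 27.9%, 15.9%: rises, then falls.

    starting material + coupling partner → target (k = 0.00640 M⁻¹ s⁻¹)
    starting material + 2 coupling partner → side product (k = 0.0730 M⁻² s⁻¹)
    starting material + protic impurity → quenched substrate (k = 0.0120 M⁻¹ s⁻¹)

With ρ from the blue run, ρ times the charged partner is 5.03 for Thursday's, and side product plus quenched substrate over target at the end of Thursday's stands at 5.27. For Monday's the same pair reads 2.51 and 2.59, and the row turns at 0.074 M of partner, with 44.3% of target.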